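All runs are simulated with made-up constants; the scatter is artificial.

Give every flask 2.0 min and leave it closed, and reckon over that time as if a molecule of substrate stood at one fork: it becomes target, or it leaves by a second way out.

| flask | substrate | reagent | initiator | remark | time |
|---|---|---|---|---|---|
| ochre | 0.012 M | 0.022 M | 0.12 mM | run made earlier |  |
| red | 0.012 M | 0.045 M | 0.12 mM | run made earlier |  |
| grey | 0.012 M | 0.11 M | 0.12 mM | run made earlier |  |
| violet | 0.012 M | 0.024 M | 0.23 mM | run made earlier |  |
| north | 0.012 M | 0.100 M | 0.080 mM |  | 2.0 min |
| east | 0.012 M | 0.0240 M | 0.12 mM |  | 2.0 min |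
| south-east | 0.012 M | 0.0240 M | 0.20 mM |  | 2.0 min |
| north-west | 0.0030 M | 0.0500 M | 0.50 mM |  | 2.0 min |

- ochre (time / s: target / %, substrate / %): 10.0: 3, 74; 12.0: 2, 71; 25.0: 7, 51; 40.0: 13, 40; 80.0: 16, 23
- red (time / s: target / %, substrate / %): 10.0: 5, 71; 20.0: 11, 53; 40.0: 18, 28; 60.0: 26, 21; 80.0: 27, 15
- grey (time / s: target / %, substrate / %): 10.0: 15, 62; 20.0: 27, 37; 40.0: 44, 14; 60.0: 58, 5; 80.0: 67, 1
- violet (time / s: target / %, substrate / %): 10.0: 5, 71; 20.0: 11, 53; 40.0: 17, 34; 60.0: 20, 23; 80.0: 24, 15

(readings scatter by 1.5 percentage points)

- a reading or a percentage of target counts all its forms, free or not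
- a reading of substrate is of its free form alone

- ranking by amount of target, in percent of the substrate charged, from high to low, at 2.0 min (north / east / south-east / north-west)
- the amount of target, in percent of the substrate charged of the flask you put first, at 2.0 min
- the amount of target, in percent of the substrate charged of the flask you put last, at 2.0 min

Read the second way first: at 10.0 s substrate plus target stands at 77.0% in ochre and 77.0% in grey, so take this loss as independent of reagent and second order in substrate, which in ochre makes 0.0311 s⁻¹ at full charge. Read the target pace from grey over its first 10.0 s, a reading of 0.0150 s⁻¹ of the charge, and scale it with reagent times initiator and, as my own assumption since no run varied substrate, inversely with the charge. Call target pace over loss pace at the start the fork odds, a selectivity factor: grey has 0.483, and north-west, with a quarter of the substrate, has 14.6. The squared fraction left averages a third over a fall to nothing, so triple the odds and expect a target share of 97.8% in north-west, whose substrate should last about 8.80 s. East, at 0.105, reckons to a target share of 24.0% of the substrate used.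

The forecast says north-west > north > south-east > east, 90% and 21%, on the view that “Target formation looks first-order in everything not yet target”; its top stands below my share.

The flask gives north-west > north > south-east > east, with 90.7% and 17.5%, so the forecast holds, and a reagent charge of 0.0310 M would move its top by 5 points. North-west holds 2.65% of homo dimer, against the 2.23% the fork odds allot to the second way out, and 6.64% as ended carrier and ended chains, which the two-way reckoning leaves aside.

    initiator → 2 initiating radical (k = 0.0190 s⁻¹)
    2 first chain carrier → ended chains (k = 8.10 × 10⁶ M⁻¹ s⁻¹)
    reagent + first chain carrier → target + second chain carrier (k = 6340 M⁻¹ s⁻¹)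
    first chain carrier → ended carrier (k = 12.4 s⁻¹)
    substrate + target ⇌ idle adduct, settled at all times (K = 127 M⁻¹)
    substrate + initiating radical → capped initiator + first chain carrier (k = 1.76 × 10⁵ M⁻¹ s⁻¹)
    substrate + second chain carrier → by-product + first chain carrier (k = 27300 M⁻¹ s⁻¹)
    2 substrate → homo dimer (k = 1.23 M⁻¹ s⁻¹)

In the neighbour of north-west charged with 0.012 M of substrate, the odds are 0.914, which reckons to a share of 73.3%; the computed target is 70.5%.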